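## Analysis of the target

The target is a flavanone. Ring A is a benzene substituted at five of its six positions (C4a acyl, C5 OH, C7 OMe, C8 prenyl, C8a O1, only C6 is H), ring C is the dihydropyranone (O1, C2, C3, C4=O), and ring B is a 3-hydroxy-4-methoxyphenyl group on C2. C2 is the only stereocentre and reads as (S) from the SMILES (O1 > C1' > C3 > H), so the problem is one of absolute configuration only. That centre is fragile: O1 is a phenoxide leaving group β to the C4 ketone, so deprotonation at C3 can open ring C to an achiral chalcone that recloses as the racemate, and the para 4'-OMe makes ionisation of C2–O1 under strong acid conceivable. The prenyl alkene at C8 rules out hydrogenolysis, electrophilic halogenation and warm protic or Lewis acid. Two phenols must end free (the chelated 5-OH and the 3'-OH) while 7-OMe and 4'-OMe stay, so O5 must be told apart from O7 and the prenyl group must sit at C8, not C6. The route rests on C8a being ortho to C4a, the carbon that carries the C4 carbonyl: a fluorine on C8a is activated for displacement, and the oxygens on C5 and C7 are both meta to C8a and cannot donate onto it. O1–C8a can therefore be made last, from a C2 carbinol oxygen whose C–O bond already holds the configuration, and the same fluorine directs lithiation to its two neighbours, the future C8 and C4a.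

## Retrosynthetic reasoning

**15 back to 13 (O–CH3 at C5, O–CH2Ph at C3').** The two free phenols are masked as a methyl and a benzyl ether. Of the three methyl ethers in 13, only the one on C5 is peri to the C4 carbonyl and can sit in a six-membered chelate with a boron trihalide, so O5 and O7 need not be differentiated earlier and ring A can come from a symmetrical dimethoxyarene. Benzyl is chosen for O3' because the benzylated acid 5 is an article of commerce and the group is inert to the bases and organolithiums used earlier. The forward step must remove both groups through the intermediate 14 without touching 7-OMe, 4'-OMe, the prenyl group or C2.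

**13 back to 12 (O1–C8a).** Ring C is opened at the aryl–oxygen bond rather than at O1–C2. Cutting O1–C2 would mean either an invertive substitution at an electron-rich benzylic carbon or a conjugate addition through the achiral chalcone. Cutting O1–C8a leaves the C2–O bond intact, so the configuration is carried in unchanged from an acyclic carbinol. The forward reaction needs the alkoxide of 12 to attack the fluorinated carbon faster than it fragments or dehydrates, and needs 13 to survive the medium.

**12 back to 11 and 10 (C4–C4a).** The β-hydroxy ketone is cut at the aryl–carbonyl bond, not at C2–C3. An aldol construction of C2–C3 from a methyl ketone and an aromatic aldehyde gives only moderate enantiocontrol with chiral boron enolates and forms the sensitive aldol under enolate conditions. Cutting C4–C4a puts the stereocentre into the hydroxy amide 10, where it can be set by a ketone reduction of well-established sense, and makes the route convergent. The aryllithium 11 must acylate exactly once, which the N-methoxy-N-methylamide ensures.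

**11 back to 4, and 4 back to 1 and 2 through 3 (C4a–Li, C8–C1'' of the prenyl group).** Both carbons flanking the fluorine of 1 lie between F and OMe and are the most acidic ring positions. The first lithiation (3) takes the prenyl group from 2, and the second, at the one remaining F/OMe-flanked C–H of 4, gives 11. Prenyl goes in first because a ketone would not survive a later lithiation. The gain is the complete ring A pattern from one commercial arene without any electrophilic substitution on a prenylated ring.

**10 back to 9, and 9 back to 5 and 6 through 7 and 8 (C2–H, C3–C4 of the amide chain).** The carbinol comes from enantioselective transfer hydrogenation of the aryl ketone in 9, a substrate class for which the facial preference is dictated by the aryl group. 9 comes from C-acylation of the amide enolate 8 with the acyl imidazole 7 made from acid 5.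

## Alternatives that were turned down

**Alternative 1:** Biosynthetic logic. The disconnection removes ring A altogether: the cinnamic acid A1, activated as a thioester, is extended by a chalcone synthase with three malonate units (forming C4–C4a, C5–C6 and C7–C8), ring A closes by Claisen condensation (C4a–C8a), and chalcone isomerase closes O1–C2 to give the (2S)-flavanone A2.
- For it: nothing else builds the core in so few operations, and the isomerase delivers C2 at neutral pH with essentially perfect fidelity. On both points it is stronger than the chosen route.
- Against it: the 3-hydroxy-4-methoxy starter is not the native substrate of the synthase. More seriously, A2 still lacks the two features that make this target hard. Prenylation of a free phloroglucinol ring gives C6, C8 and O-alkylation together and needs base, which endangers C2. Methylation must then pick O7 over O5 and O3'.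
- Comparison: the chosen route fixes the C8 prenyl group and the O5/O7 pattern on ring A before the stereocentre exists, by chemistry whose regiochemistry follows from one fluorine substituent.

**Alternative 2:** Disconnection of C2–C3. The diazo keto ester A3 carries ring B as a benzyl ether on the ortho oxygen. A chiral dirhodium carboxylate generates the carbenoid, which inserts into the O-benzylic C–H bond, closing ring C and setting C2 to give A4. Fluoride-induced ester cleavage, decarboxylation and desilylation would follow.
- For it: the ether in A3 is trivial to make, the enantio-determining step is catalytic and ring-forming, and the end-game needs only fluoride rather than a boron trihalide. That is a real advantage over step 6.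
- Against it: an acceptor/acceptor carbenoid ortho to an aryl ether oxygen prefers attack on the oxygen lone pair. That gives a five-membered oxonium ylide and benzyl shift rather than a six-membered C–H insertion. The prenyl alkene and ring B are further carbenoid traps. In A4, C3 is flanked by two carbonyls while O1 is a β leaving group, so the C2 configuration is in its most labile state just when base or fluoride is applied for decarboxylation. A3 also still needs a hexasubstituted ring A with O5 and O7 differentiated.
- Comparison: the chosen route keeps C3 singly activated, reaches its precursor in fewer steps, and has no competing carbenoid manifolds.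

**Alternative 3:** Disconnection of ring A at C4a–C5 and C8–C8a. The enantiopure bromodihydropyranone A5 acts as dienophile toward the prenyl-bearing silyl ketene acetal diene A6. Dehydrobromination and loss of the acetal oxygen substituents aromatise the adduct to A7, which needs only desilylation.
- For it: C2 would come from a reliable asymmetric hetero-Diels–Alder reaction, and ring A appears with 5-OH free and 7-OMe in place. No late ether cleavage is needed. On this point it is stronger than the chosen route.
- Against it: the double bond of A5 is a vinylogous ester and a poor partner for an electron-rich diene, and such dienes work best with quinones. A6 is hydrolytically fragile and hindered at the very terminus that must bond to the oxygenated carbon. A stepwise Michael pathway and incomplete aromatisation are likely. The elimination steps pass through β-aryloxy ketone intermediates under base or heat, again exposing C2.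
- Comparison: the chosen route starts from an intact benzene ring and forms each bond by a reaction with firm precedent on closely related substrates. Its price is the final boron-mediated deprotection.

Key step: step 5

Assumption: 3-(benzyloxy)-4-methoxybenzoic acid (5) is taken as a purchasable starting material, and the configuration to be made is (2S), as read from the SMILES.

## Route

**Step 1**
Reactants: 1 1-fluoro-3,5-dimethoxybenzene; 2 prenyl bromide (1-bromo-3-methylbut-2-ene)
Product: 4 1-fluoro-3,5-dimethoxy-2-(3-methylbut-2-en-1-yl)benzene, via 2-fluoro-4,6-dimethoxyphenyllithium 3 (not isolated)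
Conditions: n-BuLi (1.05 equiv), THF, −78 °C, 1 h; CuBr·SMe2 (10 mol %), then 2 (1.2 equiv), −78 → −20 °C; aq NH4Cl
Reagents that add atoms: none
Why: Directed ortho-lithiation; the C2–H of 1 lies between F and OMe and should be the most acidic ring proton (C4–H has two ortho methoxy groups but no ortho fluorine), and at −78 °C loss of LiF to an aryne is slow. Copper-catalysed allylic substitution of 2 by the aryl nucleophile should then occur at the primary carbon (SN2 rather than SN2') to give the linear prenyl arene.

**Step 2**
Reactants: 5 3-(benzyloxy)-4-methoxybenzoic acid; 6 N-methoxy-N-methylacetamide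
Product: 9 3-[3-(benzyloxy)-4-methoxyphenyl]-N-methoxy-N-methyl-3-oxopropanamide, via acylimidazole 7 (not isolated), via amide lithium enolate 8 (not isolated)
Conditions: 5, 1,1'-carbonyldiimidazole (1.1 equiv), THF, 25 °C, 1 h; separately 6 (2.3 equiv), LiN(i-Pr)2 (2.3 equiv), THF, −78 °C; add 7, −78 → −40 °C; 1 M aq HCl
Reagents that add atoms: none
Why: Crossed Claisen-type C-acylation of an amide enolate by an acyl imidazole; the β-keto amide is deprotonated as it forms by the second equivalent of 8, which blocks a second acylation, and the aroyl partner has no α-hydrogen.

**Step 3**
Reactants: 9 3-[3-(benzyloxy)-4-methoxyphenyl]-N-methoxy-N-methyl-3-oxopropanamide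
Product: 10 (3S)-3-[3-(benzyloxy)-4-methoxyphenyl]-3-hydroxy-N-methoxy-N-methylpropanamide
Conditions: RuCl[(S,S)-TsDPEN](p-cymene) (1 mol %), HCO2H–Et3N (5:2), EtOAc, 35 °C
Reagents that add atoms: none
Why: Noyori asymmetric transfer hydrogenation of an aryl ketone; the (S,S)-catalyst recognises the aryl group as it does in acetophenone, where it gives the (S)-carbinol, and because the CH2C(O)N chain ranks below the aryl group just as methyl does, the product should be (S)-10. Benzyl ether, N–O bond and amide are inert to the ruthenium hydride.

**Step 4**
Reactants: 4 1-fluoro-3,5-dimethoxy-2-(3-methylbut-2-en-1-yl)benzene; 10 (3S)-3-[3-(benzyloxy)-4-methoxyphenyl]-3-hydroxy-N-methoxy-N-methylpropanamide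
Product: 12 (3S)-3-[3-(benzyloxy)-4-methoxyphenyl]-1-[2-fluoro-4,6-dimethoxy-3-(3-methylbut-2-en-1-yl)phenyl]-3-hydroxypropan-1-one, via prenylated aryllithium 11 (not isolated)
Conditions: 4 (2.4 equiv), n-BuLi (2.2 equiv), THF, −78 °C, 1.5 h; 10 (1.0 equiv) in THF, −78 → −55 °C; aq NH4Cl at −78 °C
Reagents that add atoms: none
Why: A second directed ortho-lithiation at the only remaining C–H flanked by F and OMe, then Weinreb ketone synthesis; the first equivalent of 11 merely deprotonates the hydroxyl (returning 4, which is recovered) and the second adds to give the chelated tetrahedral adduct, which cannot add again and releases the ketone only on work-up. The carbinol centre is a lithium alkoxide at −78 °C throughout and is not touched.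

**Step 5**
Reactants: 12 (3S)-3-[3-(benzyloxy)-4-methoxyphenyl]-1-[2-fluoro-4,6-dimethoxy-3-(3-methylbut-2-en-1-yl)phenyl]-3-hydroxypropan-1-one
Product: 13 (2S)-2-[3-(benzyloxy)-4-methoxyphenyl]-5,7-dimethoxy-8-(3-methylbut-2-en-1-yl)-2,3-dihydro-4H-chromen-4-one
Conditions: Cs2CO3 (1.5 equiv), dry DMF (0.02 M), 0 → 25 °C; pH 7 phosphate buffer
Reagents that add atoms: none
Why: Carbonate reversibly deprotonates the secondary hydroxyl, and the alkoxide adds to the fluorine-bearing carbon (the future C8a) to give a Meisenheimer anion whose charge rests on C4a, C6 and C8 and is taken up by the C4 carbonyl; loss of fluoride then completes an addition–elimination in which fluorine is the best leaving group because addition is rate-limiting. The closest known reaction type is the intramolecular nucleophilic aromatic etherification of ortho-fluoroaryl ketones by tethered oxygen nucleophiles used for chroman-4-ones, chromones and xanthones. Ring C closes in a 6-exo-trig addition at the aromatic carbon. No stereocentre is created: C2 should keep its (S) configuration because its C–O bond, made in step 3, is never broken. The step needs cyclisation to outrun three processes: retro-aldol cleavage of the same alkoxide (which would scramble C2 if it re-adds), E1cB dehydration through the C3 enolate, and base-induced opening of ring C in 13. The substrate helps because both methoxy groups are meta to the attacked carbon and none sits on a charge-bearing position, the six-membered transition state holds the carbonyl in the ring plane for full activation, and fluoride is a leaving group only in this manifold. A weak, sparingly soluble base at high dilution and low temperature keeps the alkoxide and enolate concentrations low, and a buffered quench protects the product.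

**Step 6**
Reactants: 13 (2S)-2-[3-(benzyloxy)-4-methoxyphenyl]-5,7-dimethoxy-8-(3-methylbut-2-en-1-yl)-2,3-dihydro-4H-chromen-4-one
Product: 15 (2S)-5-hydroxy-2-(3-hydroxy-4-methoxyphenyl)-7-methoxy-8-(3-methylbut-2-en-1-yl)-2,3-dihydro-4H-chromen-4-one, via 3'-O-debenzylated flavanone 14 (not isolated)
Conditions: BCl3 (5 equiv), C6HMe5 (3 equiv), CH2Cl2, −78 °C, 30 min; then −78 → 0 °C; cold aq NaHCO3
Reagents that add atoms: none
Why: Lewis-acid ether cleavage; at −78 °C BCl3 activates the benzyl ether and the benzyl cation is passed to pentamethylbenzene, a non-basic scavenger that keeps it away from the prenyl alkene and the arenes, giving 14 as its boron aryloxide. On warming, the C4 carbonyl and the peri C5 methoxy group form a six-membered boron chelate from which chloride removes the methyl group, an activation the 7- and 4'-methyl ethers lack.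

## Compound list

1 | 1-fluoro-3,5-dimethoxybenzene | COc1cc(F)cc(OC)c1 | starting material
2 | prenyl bromide (1-bromo-3-methylbut-2-ene) | CC(C)=CCBr | starting material
3 | 2-fluoro-4,6-dimethoxyphenyllithium | [Li]c1c(F)cc(OC)cc1OC | intermediate
4 | 1-fluoro-3,5-dimethoxy-2-(3-methylbut-2-en-1-yl)benzene | COc1cc(OC)c(CC=C(C)C)c(F)c1 | intermediate
5 | 3-(benzyloxy)-4-methoxybenzoic acid | COc1ccc(C(=O)O)cc1OCc1ccccc1 | starting material
6 | N-methoxy-N-methylacetamide | CC(=O)N(C)OC | starting material
7 | [3-(benzyloxy)-4-methoxyphenyl](1H-imidazol-1-yl)methanone | COc1ccc(C(=O)n2ccnc2)cc1OCc1ccccc1 | intermediate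
8 | lithium 1-[methoxy(methyl)amino]ethen-1-olate | C=C(O[Li])N(C)OC | intermediate
9 | 3-[3-(benzyloxy)-4-methoxyphenyl]-N-methoxy-N-methyl-3-oxopropanamide | COc1ccc(C(=O)CC(=O)N(C)OC)cc1OCc1ccccc1 | intermediate
10 | (3S)-3-[3-(benzyloxy)-4-methoxyphenyl]-3-hydroxy-N-methoxy-N-methylpropanamide | COc1ccc([C@@H](O)CC(=O)N(C)OC)cc1OCc1ccccc1 | intermediate
11 | [2-fluoro-4,6-dimethoxy-3-(3-methylbut-2-en-1-yl)phenyl]lithium | [Li]c1c(F)c(CC=C(C)C)c(OC)cc1OC | intermediate
12 | (3S)-3-[3-(benzyloxy)-4-methoxyphenyl]-1-[2-fluoro-4,6-dimethoxy-3-(3-methylbut-2-en-1-yl)phenyl]-3-hydroxypropan-1-one | COc1ccc([C@@H](O)CC(=O)c2c(OC)cc(OC)c(CC=C(C)C)c2F)cc1OCc1ccccc1 | intermediate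
13 | (2S)-2-[3-(benzyloxy)-4-methoxyphenyl]-5,7-dimethoxy-8-(3-methylbut-2-en-1-yl)-2,3-dihydro-4H-chromen-4-one | COc1ccc([C@@H]2CC(=O)c3c(OC)cc(OC)c(CC=C(C)C)c3O2)cc1OCc1ccccc1 | intermediate
14 | (2S)-2-(3-hydroxy-4-methoxyphenyl)-5,7-dimethoxy-8-(3-methylbut-2-en-1-yl)-2,3-dihydro-4H-chromen-4-one (present in the flask as its boron aryloxide) | COc1ccc([C@@H]2CC(=O)c3c(OC)cc(OC)c(CC=C(C)C)c3O2)cc1O | intermediate
15 | (2S)-5-hydroxy-2-(3-hydroxy-4-methoxyphenyl)-7-methoxy-8-(3-methylbut-2-en-1-yl)-2,3-dihydro-4H-chromen-4-one | COc1ccc([C@@H]2CC(=O)c3c(O)cc(OC)c(CC=C(C)C)c3O2)cc1O | target

## Step count and least certain steps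

Total: 6 steps. Longest linear sequence: 5 steps (5 → 9 → 10 → 12 → 13 → 15); the ring A branch (1 → 4) joins at step 4.

**Step 5 (key step).** The most likely failure is that the alkoxide fragments by retro-aldol cleavage, or the C3 enolate dehydrates, faster than the oxygen attacks a ring that is electron-rich, ortho-alkylated and activated by a single ketone. Reversible fragmentation would also erode the configuration at C2, as would base-induced opening and reclosure of ring C in the product.
Fallback: keep fluoride displacement for the ring closure but separate it from the stereocentre. Setting out from 4 and 6, the aryllithium 11 is acylated with 6 to give 1-[2-fluoro-4,6-dimethoxy-3-(3-methylbut-2-en-1-yl)phenyl]ethan-1-one F1. Claisen formylation with ethyl formate and NaH, then warming with K2CO3 in DMF, lets the enolate oxygen displace fluorine (no aldol unit is present to cleave or dehydrate) and gives 5,7-dimethoxy-8-(3-methylbut-2-en-1-yl)-4H-chromen-4-one F2. Base-free asymmetric conjugate addition of [3-(benzyloxy)-4-methoxyphenyl]boronic acid F3 under Pd(OCOCF3)2 with a tert-butyl pyridine-oxazoline ligand (NH4PF6, water, 1,2-dichloroethane, 60 °C; the ligand antipode chosen for the 2S series) returns to the route at 13.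

**Step 1.** Lithiation may partition between C2 and C4 (the position between the two methoxy groups), since butyllithium responds to coordination as well as acidity.
Fallback: fix the site by electrophilic substitution instead of deprotonation. Setting out from 1, bromination with N-bromosuccinimide in acetonitrile should occur at the less hindered position ortho to one methoxy group and para to the other, giving 2-bromo-1-fluoro-3,5-dimethoxybenzene F4. Bromine–lithium exchange with n-BuLi at −78 °C then delivers 3 regiospecifically, where the route is rejoined.

**Step 4.** Two things may go wrong. Metalation could compete at the doubly activated benzylic-allylic methylene of 4. The ortho-fluoroaryllithium could also lose LiF to an aryne if the hindered nucleophile has to be warmed to add to the amide alkoxide, and enolisation of the amide would return starting material.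
Fallback: make the nucleophile by halogen–metal exchange and use magnesium. Setting out from 1 through the bromide F4 of the preceding fallback, directed magnesiation at the remaining F/OMe-flanked C–H with (2,2,6,6-tetramethylpiperidin-1-yl)MgCl·LiCl (an amide base that leaves the bromine in place) and copper-catalysed prenylation with 2 give 2-bromo-3-fluoro-1,5-dimethoxy-4-(3-methylbut-2-en-1-yl)benzene F5. Bromine–magnesium exchange with i-PrMgCl·LiCl gives [2-fluoro-4,6-dimethoxy-3-(3-methylbut-2-en-1-yl)phenyl]magnesium chloride F6, which tolerates 0 °C and is added to 10 (hydroxyl first deprotonated with i-PrMgCl), returning to the route at 12.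

**Step 6.** The warmer phase needed for the chelated methyl ether may bring acid-mediated hydrochlorination or cationic reaction of the prenyl alkene, partial loss of the 4'-methyl ether next to the boron-bound 3'-oxygen, or erosion at C2 through Lewis-acid-assisted opening of ring C.
Fallback: separate the two cleavages by mechanism. Setting out from 13, MgI2·OEt2 in toluene/THF at 60 °C removes only the peri methyl group (iodide attack on the magnesium chelate) to give (2S)-2-[3-(benzyloxy)-4-methoxyphenyl]-5-hydroxy-7-methoxy-8-(3-methylbut-2-en-1-yl)-2,3-dihydro-4H-chromen-4-one F7. The benzyl ether is then cleaved with BCl3 and C6HMe5 held at −78 °C, where the alkene should be inert, arriving at 15.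

## Further compounds

F1 | step 5 | 1-[2-fluoro-4,6-dimethoxy-3-(3-methylbut-2-en-1-yl)phenyl]ethan-1-one | CC(=O)c1c(OC)cc(OC)c(CC=C(C)C)c1F
F2 | step 5 | 5,7-dimethoxy-8-(3-methylbut-2-en-1-yl)-4H-chromen-4-one | COc1cc(OC)c2c(=O)ccoc2c1CC=C(C)C
F3 | step 5 | [3-(benzyloxy)-4-methoxyphenyl]boronic acid | COc1ccc(B(O)O)cc1OCc1ccccc1
F4 | step 1 | 2-bromo-1-fluoro-3,5-dimethoxybenzene | COc1cc(F)c(Br)c(OC)c1
F5 | step 4 | 2-bromo-3-fluoro-1,5-dimethoxy-4-(3-methylbut-2-en-1-yl)benzene | COc1cc(OC)c(Br)c(F)c1CC=C(C)C
F6 | step 4 | [2-fluoro-4,6-dimethoxy-3-(3-methylbut-2-en-1-yl)phenyl]magnesium chloride | Cl[Mg]c1c(F)c(CC=C(C)C)c(OC)cc1OC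
F7 | step 6 | (2S)-2-[3-(benzyloxy)-4-methoxyphenyl]-5-hydroxy-7-methoxy-8-(3-methylbut-2-en-1-yl)-2,3-dihydro-4H-chromen-4-one | COc1ccc([C@@H]2CC(=O)c3c(O)cc(OC)c(CC=C(C)C)c3O2)cc1OCc1ccccc1
A1 | alternative 1 | isoferulic acid, (E)-3-(3-hydroxy-4-methoxyphenyl)prop-2-enoic acid | COc1ccc(/C=C/C(=O)O)cc1O
A2 | alternative 1 | (2S)-hesperetin | COc1ccc([C@@H]2CC(=O)c3c(O)cc(O)cc3O2)cc1O
A3 | alternative 2 | 2-(trimethylsilyl)ethyl 3-[2-{[3-(tert-butyldimethylsilyloxy)-4-methoxyphenyl]methoxy}-6-(tert-butyldimethylsilyloxy)-4-methoxy-3-(3-methylbut-2-en-1-yl)phenyl]-2-diazo-3-oxopropanoate | COc1ccc(COc2c(CC=C(C)C)c(OC)cc(O[Si](C)(C)C(C)(C)C)c2C(=O)C(=[N+]=[N-])C(=O)OCC[Si](C)(C)C)cc1O[Si](C)(C)C(C)(C)C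
A4 | alternative 2 | 2-(trimethylsilyl)ethyl (2S,3-trans)-5,3'-bis-O-(tert-butyldimethylsilyl)flavanone-3-carboxylate bearing 7-OMe, 4'-OMe and 8-prenyl | COc1ccc([C@@H]2[C@@H](C(=O)OCC[Si](C)(C)C)C(=O)c3c(O[Si](C)(C)C(C)(C)C)cc(OC)c(CC=C(C)C)c3O2)cc1O[Si](C)(C)C(C)(C)C
A5 | alternative 3 | (2S)-5-bromo-2-[3-(tert-butyldimethylsilyloxy)-4-methoxyphenyl]-2,3-dihydro-4H-pyran-4-one | COc1ccc([C@@H]2CC(=O)C(Br)=CO2)cc1O[Si](C)(C)C(C)(C)C
A6 | alternative 3 | 1,3-dimethoxy-7-methyl-1-(trimethylsilyloxy)octa-1,3,6-triene | COC(O[Si](C)(C)C)=CC(OC)=CCC=C(C)C
A7 | alternative 3 | (2S)-3'-O-(tert-butyldimethylsilyl) ether of the target | COc1ccc([C@@H]2CC(=O)c3c(O)cc(OC)c(CC=C(C)C)c3O2)cc1O[Si](C)(C)C(C)(C)C
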